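**Retrosynthetic overview**
1. The C40 chain is cut at C11=C12 and C11'=C12' into C15 phosphonium salt 15 (ring A, the trihydroxycyclohexane end), C10 dialdehyde 27 and C15 phosphonium salt 26 (ring B, the 7-oxabicyclo[2.2.1]heptane end); two Wittig reactions join them.
2. Both salts come from one α-ketol, cyclohexanone 7 (C3–OSi, C5=O, C6–OH, C6–CH2OBn). Ring A needs one equatorial methyl addition at C5; ring B needs C5 methylenation, closure of the O6→C3 bridge by inversion/inversion, and exo hydration at C5.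
3. Ketol 7 is made from the acyclic, achiral keto aldehyde 4 and the acetaldehyde enol silane 5 in one flask: aldol (C3–C4), then crossed benzoin (C5–C6). Aldehyde 4 comes from Weinreb amide 1 and prenylmagnesium chloride 2.
4. Enabling feature: in ring A the sequence C3(OH)–C4H2–C5(O)–C6(OH) is a β-hydroxy carbonyl (C3/C5) fused to an α-hydroxy carbonyl (C5/C6) around the C4–C5 unit, and C1 is quaternary. The ring therefore opens to a 1,4-keto aldehyde (C3, C6) and a two-carbon enolate/acyl-anion unit (C4–C5). Ring B has the same C3 and C6 configuration.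
5. Ring order: the carbocycle common to rings A and B (step 3), then the oxygen bridge of ring B (step 12), then the polyene.

Key step: step 3

Remark on the chemistry: ring carbons carry carotenoid numbers (C1 quaternary, C3 secondary carbinol, C5 methyl-bearing, C6 chain-bearing; primes for ring B). Compounds 1, 2, 5, 11 and 27 are taken as commercial. For both chiral catalysts of step 3, the enantiomer with the facial preference stated there is meant.

**Route**

Step 1
Reactants: 1 2-(benzyloxy)-N-methoxy-N-methylacetamide; 2 prenylmagnesium chloride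
Product: 3 1-(benzyloxy)-3,3-dimethylpent-4-en-2-one
Conditions: THF, −78 → 0 °C; aq. NH4Cl
Reagents that add atoms: none
Why: Weinreb ketone synthesis in which the allylic Grignard reagent reacts through its γ-carbon (allyl transposition, six-membered transition state), so the more substituted terminus bonds to the acyl carbon and the chelated tetrahedral intermediate prevents over-addition, giving the ketone with the quaternary C1 and a vinyl group.

Step 2
Reactants: 3 1-(benzyloxy)-3,3-dimethylpent-4-en-2-one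
Product: 4 5-(benzyloxy)-3,3-dimethyl-4-oxopentanal
Conditions: PdCl2(PhCN)2 (cat.), CuCl2 (cat.), AgNO2 (cat.), O2 (1 atm), t-BuOH/MeNO2, rt
Reagents that add atoms: dioxygen, O=O
Why: Aldehyde-selective (anti-Markovnikov) Wacker-type oxidation with a nitrite co-catalyst; the quaternary allylic carbon blocks oxygen delivery to the internal alkene carbon, so the terminal carbon should become the C3 aldehyde while ketone and benzyl ether stay untouched.

Step 3
Reactants: 4 5-(benzyloxy)-3,3-dimethyl-4-oxopentanal; 5 tert-butyldimethyl(vinyloxy)silane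
Product: 7 (2R,5R)-2-[(benzyloxy)methyl]-5-[(tert-butyldimethylsilyl)oxy]-2-hydroxy-3,3-dimethylcyclohexan-1-one, via silyloxy keto aldehyde 6 (not isolated)
Conditions: 5 (1.5 equiv), chiral confined IDPi Brønsted acid (N-triflyl imidodiphosphorimidate HN[P(=NSO2CF3)(O2Ar*)]2 built on two 3,3'-diaryl-1,1'-bi-2-naphthol units, 1 mol %), toluene, −40 °C; then in the same flask chiral aminoindanol-derived N-pentafluorophenyl triazolium tetrafluoroborate (10 mol %), Et3N (20 mol %), THF, 23 °C
Reagents that add atoms: none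
Why: The silylated IDPi ion pair activates only the aldehyde of 4 and enol silane 5 adds once to its Si face (catalytic asymmetric Mukaiyama aldol with silyl transfer), forming C3–C4 and giving the β-silyloxy aldehyde 6 with C3 set by the catalyst; the carbene from the triazolium salt then turns the new aldehyde into an acyl-anion equivalent at C5 (its hydroxy-enamine adduct) that adds to the C6 ketone (intramolecular crossed aldehyde–ketone benzoin), forming C5–C6. The closest known reactions are the catalytic single aldolization of acetaldehyde enol silanes with aliphatic aldehydes and the carbene-catalysed benzoin cyclisation of keto aldehydes to six-membered tertiary α-ketols, here run one after the other without isolation. The ring closes in the 6-exo-trig mode (the attacked C=O is exocyclic to the forming ring), helped by the gem-dimethyl effect of C1. C6 is set by the chiral carbene, chosen to add to the Si face of the ketone; this is the matched case with the chair in which the C3 silyloxy and the C6 benzyloxymethyl groups are both equatorial, so C3–O and C6–OH end up cis. Three selectivities are needed: only the aldehyde of 4 is activated because the ketone is neopentylic; aldehyde 6 is too large for a second aldolization inside the confined catalyst; and when the carbene is added, 6 is the only aldehyde left and the quaternary C1 keeps the ketone from enolising toward the ring.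

Step 4
Reactants: 7 (2R,5R)-2-[(benzyloxy)methyl]-5-[(tert-butyldimethylsilyl)oxy]-2-hydroxy-3,3-dimethylcyclohexan-1-one
Product: 8 (1S,2R,5R)-2-[(benzyloxy)methyl]-5-[(tert-butyldimethylsilyl)oxy]-1,3,3-trimethylcyclohexane-1,2-diol
Conditions: MeLi (3.5 equiv), CeCl3 (3.5 equiv), THF, −78 °C; aq. NH4Cl
Reagents that add atoms: methyllithium, C[Li]
Why: Organocerium 1,2-addition to the C5 ketone after deprotonation of the C6 hydroxyl; in the chair with the C3 silyloxy and C6 benzyloxymethyl groups equatorial the axial C1 methyl blocks axial attack, so methyl should enter equatorially on the face of the axial C6 alkoxide, making C5 (S) with a trans-diaxial 5,6-diol, while the weakly basic cerium reagent suppresses enolisation and β-elimination of the silyloxy group.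

Step 5
Reactants: 8 (1S,2R,5R)-2-[(benzyloxy)methyl]-5-[(tert-butyldimethylsilyl)oxy]-1,3,3-trimethylcyclohexane-1,2-diol
Product: 9 (1S,2R,5R)-5-[(tert-butyldimethylsilyl)oxy]-2-(hydroxymethyl)-1,3,3-trimethylcyclohexane-1,2-diol
Conditions: H2 (1 atm), Pd/C, EtOAc, rt
Reagents that add atoms: none
Why: Hydrogenolysis of the benzyl ether; no alkene is present and the silyl ether and tertiary alcohols are inert.

Step 6
Reactants: 9 (1S,2R,5R)-5-[(tert-butyldimethylsilyl)oxy]-2-(hydroxymethyl)-1,3,3-trimethylcyclohexane-1,2-diol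
Product: 10 (1S,2S,4R)-4-[(tert-butyldimethylsilyl)oxy]-1,2-dihydroxy-2,6,6-trimethylcyclohexane-1-carbaldehyde
Conditions: SO3·pyridine, DMSO, i-Pr2NEt, CH2Cl2, 0 °C
Reagents that add atoms: none
Why: Parikh–Doering oxidation of the only primary alcohol; the tertiary alcohols cannot be oxidised and the mild, non-acidic conditions avoid glycol cleavage and α-ketol shift.

Step 7
Reactants: 10 (1S,2S,4R)-4-[(tert-butyldimethylsilyl)oxy]-1,2-dihydroxy-2,6,6-trimethylcyclohexane-1-carbaldehyde; 11 ethyl (2E)-4-(diethoxyphosphoryl)-3-methylbut-2-enoate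
Product: 12 ethyl (2E,4E)-5-[(1S,2S,4R)-4-[(tert-butyldimethylsilyl)oxy]-1,2-dihydroxy-2,6,6-trimethylcyclohexyl]-3-methylpenta-2,4-dienoate
Conditions: 11 (3 equiv), LiN(SiMe3)2 (2.9 equiv), THF, −78 → 0 °C
Reagents that add atoms: none
Why: Horner–Wadsworth–Emmons olefination through the α-carbon of the vinylogous phosphonate anion should give the (E)-C7=C8 bond with the (2E) trisubstituted bond carried by the reagent (any 2Z isomer is removed by chromatography), and the phosphonate anion is too weakly basic to deprotonate the tertiary alcohols, so retro-aldol is not expected.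

Step 8
Reactants: 12 ethyl (2E,4E)-5-[(1S,2S,4R)-4-[(tert-butyldimethylsilyl)oxy]-1,2-dihydroxy-2,6,6-trimethylcyclohexyl]-3-methylpenta-2,4-dienoate
Product: 13 (1S,2S,4R)-4-[(tert-butyldimethylsilyl)oxy]-1-[(1E,3E)-5-hydroxy-3-methylpenta-1,3-dien-1-yl]-2,6,6-trimethylcyclohexane-1,2-diol
Conditions: i-Bu2AlH (5 equiv), CH2Cl2, −78 °C; Rochelle salt
Reagents that add atoms: none
Why: Aluminium hydride 1,2-reduction of the dienoate to the allylic alcohol without touching the diene or the silyl ether.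

Step 9
Reactants: 13 (1S,2S,4R)-4-[(tert-butyldimethylsilyl)oxy]-1-[(1E,3E)-5-hydroxy-3-methylpenta-1,3-dien-1-yl]-2,6,6-trimethylcyclohexane-1,2-diol
Product: 15 {(2E,4E)-5-[(1S,2S,4R)-4-[(tert-butyldimethylsilyl)oxy]-1,2-dihydroxy-2,6,6-trimethylcyclohexyl]-3-methylpenta-2,4-dien-1-yl}triphenylphosphonium bromide, via allylic bromide 14 (not isolated)
Conditions: CBr4, PPh3, 2,6-lutidine, CH2Cl2, −20 °C; then PPh3, rt
Reagents that add atoms: carbon tetrabromide, BrC(Br)(Br)Br; triphenylphosphine, c1ccc(cc1)P(c1ccccc1)c1ccccc1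
Why: Appel bromination of the primary allylic alcohol (tertiary alcohols and the silyl ether do not react under buffered conditions) followed by SN2 quaternisation of triphenylphosphine; the neutral conditions spare the tertiary allylic C6 hydroxyl from ionisation.

Step 10
Reactants: 7 (2R,5R)-2-[(benzyloxy)methyl]-5-[(tert-butyldimethylsilyl)oxy]-2-hydroxy-3,3-dimethylcyclohexan-1-one
Product: 16 (1S,4R)-1-[(benzyloxy)methyl]-4-[(tert-butyldimethylsilyl)oxy]-2,2-dimethyl-6-methylidenecyclohexan-1-ol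
Conditions: Zn, CH2Br2, TiCl4, THF/CH2Cl2, 0 °C → rt
Reagents that add atoms: dibromomethane, BrCBr
Why: Takai–Lombardo methylenation; the non-basic zinc/titanium carbenoid should convert the hindered, enolisable α-hydroxy ketone into the exocyclic alkene without β-elimination of the silyloxy group or α-ketol shift.

Step 11
Reactants: 16 (1S,4R)-1-[(benzyloxy)methyl]-4-[(tert-butyldimethylsilyl)oxy]-2,2-dimethyl-6-methylidenecyclohexan-1-ol
Product: 17 (1S,4R)-1-[(benzyloxy)methyl]-2,2-dimethyl-6-methylidenecyclohexane-1,4-diol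
Conditions: Bu4NF, THF, 0 °C → rt
Reagents that add atoms: none
Why: Fluoride cleavage of the secondary silyl ether.

Step 12
Reactants: 17 (1S,4R)-1-[(benzyloxy)methyl]-2,2-dimethyl-6-methylidenecyclohexane-1,4-diol
Product: 19 (1S,4R)-1-[(benzyloxy)methyl]-2,2-dimethyl-6-methylidene-7-oxabicyclo[2.2.1]heptane, via iodide 18 (not isolated)
Conditions: PPh3, I2, imidazole, toluene, 0 → 40 °C; then NaH, THF, 0 → 45 °C
Reagents that add atoms: none
Why: Appel iodination of the secondary C3 alcohol with inversion (the tertiary alcohol does not react), then intramolecular Williamson etherification in which the C6 alkoxide displaces iodide from the opposite face through a boat (5-exo-tet, second inversion), so the oxygen bridge lies on the face of the original C3–O bond, as in the known closure of trans-4-halocyclohexanols to 7-oxabicyclo[2.2.1]heptanes.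

Step 13
Reactants: 19 (1S,4R)-1-[(benzyloxy)methyl]-2,2-dimethyl-6-methylidene-7-oxabicyclo[2.2.1]heptane
Product: 20 (1R,2R,4R)-1-[(benzyloxy)methyl]-2,6,6-trimethyl-7-oxabicyclo[2.2.1]heptan-2-ol
Conditions: Mn(dpm)3 (dpm = dipivaloylmethanato, cat.), PhSiH3, O2 (1 atm), i-PrOH/CH2Cl2, 0 °C; then PPh3
Reagents that add atoms: dioxygen, O=O
Why: Mukaiyama hydration (hydrogen-atom transfer to the CH2 terminus, then O2 capture by the tertiary C5 radical, Markovnikov); the radical should be trapped on the exo face, syn to the oxygen bridge, because the endo face is shielded by the endo methyl group at C1, which gives the exo hydroxyl (5'R).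

Step 14
Reactants: 20 (1R,2R,4R)-1-[(benzyloxy)methyl]-2,6,6-trimethyl-7-oxabicyclo[2.2.1]heptan-2-ol
Product: 21 (1R,2R,4R)-1-(hydroxymethyl)-2,6,6-trimethyl-7-oxabicyclo[2.2.1]heptan-2-ol
Conditions: H2 (1 atm), Pd/C, EtOAc, rt
Reagents that add atoms: none
Why: Hydrogenolysis of the benzyl ether, placed after the hydration so that no alkene is exposed to hydrogen.

Step 15
Reactants: 21 (1R,2R,4R)-1-(hydroxymethyl)-2,6,6-trimethyl-7-oxabicyclo[2.2.1]heptan-2-ol
Product: 22 (1S,2R,4R)-2-hydroxy-2,6,6-trimethyl-7-oxabicyclo[2.2.1]heptane-1-carbaldehyde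
Conditions: SO3·pyridine, DMSO, i-Pr2NEt, CH2Cl2, 0 °C
Reagents that add atoms: none
Why: Parikh–Doering oxidation of the primary alcohol; the tertiary alcohol is inert.

Step 16
Reactants: 22 (1S,2R,4R)-2-hydroxy-2,6,6-trimethyl-7-oxabicyclo[2.2.1]heptane-1-carbaldehyde; 11 ethyl (2E)-4-(diethoxyphosphoryl)-3-methylbut-2-enoate
Product: 23 ethyl (2E,4E)-5-[(1S,2R,4R)-2-hydroxy-2,6,6-trimethyl-7-oxabicyclo[2.2.1]heptan-1-yl]-3-methylpenta-2,4-dienoate
Conditions: 11 (2 equiv), LiN(SiMe3)2 (1.9 equiv), THF, −78 → 0 °C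
Reagents that add atoms: none
Why: Horner–Wadsworth–Emmons olefination of the bridgehead aldehyde should give the (E)-C7'=C8' bond; the weakly basic phosphonate anion leaves the β-hydroxyl protonated, so retro-aldol opening of the bicycle is not expected.

Step 17
Reactants: 23 ethyl (2E,4E)-5-[(1S,2R,4R)-2-hydroxy-2,6,6-trimethyl-7-oxabicyclo[2.2.1]heptan-1-yl]-3-methylpenta-2,4-dienoate
Product: 24 (1S,2R,4R)-1-[(1E,3E)-5-hydroxy-3-methylpenta-1,3-dien-1-yl]-2,6,6-trimethyl-7-oxabicyclo[2.2.1]heptan-2-ol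
Conditions: i-Bu2AlH (4 equiv), CH2Cl2, −78 °C; Rochelle salt
Reagents that add atoms: none
Why: Aluminium hydride 1,2-reduction of the dienoate to the allylic alcohol.

Step 18
Reactants: 24 (1S,2R,4R)-1-[(1E,3E)-5-hydroxy-3-methylpenta-1,3-dien-1-yl]-2,6,6-trimethyl-7-oxabicyclo[2.2.1]heptan-2-ol
Product: 26 {(2E,4E)-5-[(1S,2R,4R)-2-hydroxy-2,6,6-trimethyl-7-oxabicyclo[2.2.1]heptan-1-yl]-3-methylpenta-2,4-dien-1-yl}triphenylphosphonium bromide, via allylic bromide 25 (not isolated)
Conditions: CBr4, PPh3, 2,6-lutidine, CH2Cl2, −20 °C; then PPh3, rt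
Reagents that add atoms: carbon tetrabromide, BrC(Br)(Br)Br; triphenylphosphine, c1ccc(cc1)P(c1ccccc1)c1ccccc1
Why: Appel bromination of the primary allylic alcohol and SN2 quaternisation of triphenylphosphine under neutral conditions, which keeps the tertiary allylic bridge ether from ionising.

Step 19
Reactants: 26 {(2E,4E)-5-[(1S,2R,4R)-2-hydroxy-2,6,6-trimethyl-7-oxabicyclo[2.2.1]heptan-1-yl]-3-methylpenta-2,4-dien-1-yl}triphenylphosphonium bromide; 27 (2E,4E,6E)-2,7-dimethylocta-2,4,6-trienedial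
Product: 28 (2E,4E,6E,8E,10E,12E)-13-[(1S,2R,4R)-2-hydroxy-2,6,6-trimethyl-7-oxabicyclo[2.2.1]heptan-1-yl]-2,7,11-trimethyltrideca-2,4,6,8,10,12-hexaenal
Conditions: 27 (2.5 equiv), NaOMe, MeOH/CH2Cl2, 0 °C → rt, dark; then n-heptane, 80 °C (Z → E)
Reagents that add atoms: none
Why: Wittig olefination of the semi-stabilised allylic ylide with an excess of the symmetrical dialdehyde should stop at mono-olefination; the new C11'=C12' bond forms as an E/Z mixture that is equilibrated thermally to all-E, and the free hydroxyl is tolerated.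

Step 20
Reactants: 15 {(2E,4E)-5-[(1S,2S,4R)-4-[(tert-butyldimethylsilyl)oxy]-1,2-dihydroxy-2,6,6-trimethylcyclohexyl]-3-methylpenta-2,4-dien-1-yl}triphenylphosphonium bromide; 28 (2E,4E,6E,8E,10E,12E)-13-[(1S,2R,4R)-2-hydroxy-2,6,6-trimethyl-7-oxabicyclo[2.2.1]heptan-1-yl]-2,7,11-trimethyltrideca-2,4,6,8,10,12-hexaenal
Product: 29 3-O-(tert-butyldimethylsilyl) ether of the target, (3R,5S,6S,3'R,5'R,6'S)-3-[(tert-butyldimethylsilyl)oxy]-3',6'-epoxy-5,6,5',6'-tetrahydro-β,β-carotene-5,6,5'-triol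
Conditions: NaOMe, MeOH/CH2Cl2, 0 °C → rt, dark; then n-heptane, 80 °C (Z → E)
Reagents that add atoms: none
Why: Second Wittig olefination closes the C11=C12 bond and completes the C40 polyene; thermal equilibration should give the all-E isomer, and the tertiary alcohols and silyl ether are stable to methoxide.

Step 21
Reactants: 29 3-O-(tert-butyldimethylsilyl) ether of the target
Product: 30 (3R,5S,6S,3'R,5'R,6'S)-3',6'-epoxy-5,6,5',6'-tetrahydro-β,β-carotene-3,5,6,5'-tetrol (target, CNP0261804.1)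
Conditions: Bu4NF, THF, 0 °C, dark, argon
Reagents that add atoms: none
Why: Fluoride cleavage of the silyl ether under basic, non-acidic conditions that spare the acid-labile tertiary allylic alcohol and the polyene.

**Compound list**
1 | 2-(benzyloxy)-N-methoxy-N-methylacetamide | O=C(COCc1ccccc1)N(C)OC | starting material
2 | prenylmagnesium chloride | CC(C)=CC[Mg]Cl | starting material
3 | 1-(benzyloxy)-3,3-dimethylpent-4-en-2-one | C=CC(C)(C)C(=O)COCc1ccccc1 | intermediate
4 | 5-(benzyloxy)-3,3-dimethyl-4-oxopentanal | O=CCC(C)(C)C(=O)COCc1ccccc1 | intermediate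
5 | tert-butyldimethyl(vinyloxy)silane | C=CO[Si](C)(C)C(C)(C)C | starting material
6 | (3R)-7-(benzyloxy)-3-[(tert-butyldimethylsilyl)oxy]-5,5-dimethyl-6-oxoheptanal | O=CC[C@H](O[Si](C)(C)C(C)(C)C)CC(C)(C)C(=O)COCc1ccccc1 | intermediate
7 | (2R,5R)-2-[(benzyloxy)methyl]-5-[(tert-butyldimethylsilyl)oxy]-2-hydroxy-3,3-dimethylcyclohexan-1-one | O=C1C[C@H](O[Si](C)(C)C(C)(C)C)CC(C)(C)[C@@]1(O)COCc2ccccc2 | intermediate
8 | (1S,2R,5R)-2-[(benzyloxy)methyl]-5-[(tert-butyldimethylsilyl)oxy]-1,3,3-trimethylcyclohexane-1,2-diol | C[C@]1(O)C[C@H](O[Si](C)(C)C(C)(C)C)CC(C)(C)[C@@]1(O)COCc2ccccc2 | intermediate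
9 | (1S,2R,5R)-5-[(tert-butyldimethylsilyl)oxy]-2-(hydroxymethyl)-1,3,3-trimethylcyclohexane-1,2-diol | C[C@]1(O)C[C@H](O[Si](C)(C)C(C)(C)C)CC(C)(C)[C@@]1(O)CO | intermediate
10 | (1S,2S,4R)-4-[(tert-butyldimethylsilyl)oxy]-1,2-dihydroxy-2,6,6-trimethylcyclohexane-1-carbaldehyde | C[C@]1(O)C[C@H](O[Si](C)(C)C(C)(C)C)CC(C)(C)[C@@]1(O)C=O | intermediate
11 | ethyl (2E)-4-(diethoxyphosphoryl)-3-methylbut-2-enoate | CCOC(=O)/C=C(\C)CP(=O)(OCC)OCC | starting material
12 | ethyl (2E,4E)-5-[(1S,2S,4R)-4-[(tert-butyldimethylsilyl)oxy]-1,2-dihydroxy-2,6,6-trimethylcyclohexyl]-3-methylpenta-2,4-dienoate | CCOC(=O)/C=C(\C)/C=C/[C@]1(O)C(C)(C)C[C@@H](O[Si](C)(C)C(C)(C)C)C[C@]1(C)O | intermediate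
13 | (1S,2S,4R)-4-[(tert-butyldimethylsilyl)oxy]-1-[(1E,3E)-5-hydroxy-3-methylpenta-1,3-dien-1-yl]-2,6,6-trimethylcyclohexane-1,2-diol | OC/C=C(\C)/C=C/[C@]1(O)C(C)(C)C[C@@H](O[Si](C)(C)C(C)(C)C)C[C@]1(C)O | intermediate
14 | (1S,2S,4R)-1-[(1E,3E)-5-bromo-3-methylpenta-1,3-dien-1-yl]-4-[(tert-butyldimethylsilyl)oxy]-2,6,6-trimethylcyclohexane-1,2-diol | BrC/C=C(\C)/C=C/[C@]1(O)C(C)(C)C[C@@H](O[Si](C)(C)C(C)(C)C)C[C@]1(C)O | intermediate
15 | {(2E,4E)-5-[(1S,2S,4R)-4-[(tert-butyldimethylsilyl)oxy]-1,2-dihydroxy-2,6,6-trimethylcyclohexyl]-3-methylpenta-2,4-dien-1-yl}triphenylphosphonium bromide | [Br-].C(/C=C(\C)/C=C/[C@]1(O)C(C)(C)C[C@@H](O[Si](C)(C)C(C)(C)C)C[C@]1(C)O)[P+](c1ccccc1)(c1ccccc1)c1ccccc1 | intermediate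
16 | (1S,4R)-1-[(benzyloxy)methyl]-4-[(tert-butyldimethylsilyl)oxy]-2,2-dimethyl-6-methylidenecyclohexan-1-ol | C=C1C[C@H](O[Si](C)(C)C(C)(C)C)CC(C)(C)[C@@]1(O)COCc2ccccc2 | intermediate
17 | (1S,4R)-1-[(benzyloxy)methyl]-2,2-dimethyl-6-methylidenecyclohexane-1,4-diol | C=C1C[C@H](O)CC(C)(C)[C@@]1(O)COCc2ccccc2 | intermediate
18 | (1S,4S)-1-[(benzyloxy)methyl]-4-iodo-2,2-dimethyl-6-methylidenecyclohexan-1-ol | C=C1C[C@@H](I)CC(C)(C)[C@@]1(O)COCc2ccccc2 | intermediate
19 | (1S,4R)-1-[(benzyloxy)methyl]-2,2-dimethyl-6-methylidene-7-oxabicyclo[2.2.1]heptane | C=C1C[C@H]2CC(C)(C)[C@]1(COCc3ccccc3)O2 | intermediate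
20 | (1R,2R,4R)-1-[(benzyloxy)methyl]-2,6,6-trimethyl-7-oxabicyclo[2.2.1]heptan-2-ol | C[C@@]1(O)C[C@H]2CC(C)(C)[C@]1(COCc3ccccc3)O2 | intermediate
21 | (1R,2R,4R)-1-(hydroxymethyl)-2,6,6-trimethyl-7-oxabicyclo[2.2.1]heptan-2-ol | OC[C@]12O[C@H](CC1(C)C)C[C@@]2(C)O | intermediate
22 | (1S,2R,4R)-2-hydroxy-2,6,6-trimethyl-7-oxabicyclo[2.2.1]heptane-1-carbaldehyde | O=C[C@]12O[C@H](CC1(C)C)C[C@@]2(C)O | intermediate
23 | ethyl (2E,4E)-5-[(1S,2R,4R)-2-hydroxy-2,6,6-trimethyl-7-oxabicyclo[2.2.1]heptan-1-yl]-3-methylpenta-2,4-dienoate | CCOC(=O)/C=C(\C)/C=C/[C@]12O[C@H](CC1(C)C)C[C@@]2(C)O | intermediate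
24 | (1S,2R,4R)-1-[(1E,3E)-5-hydroxy-3-methylpenta-1,3-dien-1-yl]-2,6,6-trimethyl-7-oxabicyclo[2.2.1]heptan-2-ol | OC/C=C(\C)/C=C/[C@]12O[C@H](CC1(C)C)C[C@@]2(C)O | intermediate
25 | (1S,2R,4R)-1-[(1E,3E)-5-bromo-3-methylpenta-1,3-dien-1-yl]-2,6,6-trimethyl-7-oxabicyclo[2.2.1]heptan-2-ol | BrC/C=C(\C)/C=C/[C@]12O[C@H](CC1(C)C)C[C@@]2(C)O | intermediate
26 | {(2E,4E)-5-[(1S,2R,4R)-2-hydroxy-2,6,6-trimethyl-7-oxabicyclo[2.2.1]heptan-1-yl]-3-methylpenta-2,4-dien-1-yl}triphenylphosphonium bromide | [Br-].C(/C=C(\C)/C=C/[C@]12O[C@H](CC1(C)C)C[C@@]2(C)O)[P+](c1ccccc1)(c1ccccc1)c1ccccc1 | intermediate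
27 | (2E,4E,6E)-2,7-dimethylocta-2,4,6-trienedial | O=C/C(C)=C/C=C/C=C(\C)C=O | starting material
28 | (2E,4E,6E,8E,10E,12E)-13-[(1S,2R,4R)-2-hydroxy-2,6,6-trimethyl-7-oxabicyclo[2.2.1]heptan-1-yl]-2,7,11-trimethyltrideca-2,4,6,8,10,12-hexaenal | CC(/C=C/C=C(C)/C=C/[C@]12O[C@H](CC1(C)C)C[C@@]2(C)O)=C\C=C\C=C(C)\C=O | intermediate
29 | (3R,5S,6S,3'R,5'R,6'S)-3-[(tert-butyldimethylsilyl)oxy]-3',6'-epoxy-5,6,5',6'-tetrahydro-β,β-carotene-5,6,5'-triol | CC(/C=C/C=C(C)/C=C/[C@]12O[C@H](CC1(C)C)C[C@@]2(C)O)=C\C=C\C=C(C)\C=C\C=C(C)\C=C\[C@]1(O)C(C)(C)C[C@@H](O[Si](C)(C)C(C)(C)C)C[C@]1(C)O | intermediate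
30 | (3R,5S,6S,3'R,5'R,6'S)-3',6'-epoxy-5,6,5',6'-tetrahydro-β,β-carotene-3,5,6,5'-tetrol | CC(/C=C/C=C(C)/C=C/[C@]12O[C@H](CC1(C)C)C[C@@]2(C)O)=C\C=C\C=C(C)\C=C\C=C(C)\C=C\[C@]1(O)C(C)(C)C[C@@H](O)C[C@]1(C)O | target

**Step count and risks**
Total step count: 21. Longest linear sequence: 15 steps (steps 1–3, 10–21).

Steps most likely to fail:

1. Step 3. The two catalytic events may not hand over cleanly (oligomerisation of the acetaldehyde enolate equivalent, attack at the ketone, or quenching of the carbene by residual acid). Facial selectivity at C6 in the ring closure may also erode through a mismatched substrate preference or equilibration by retro-benzoin. Fallback, from 4: Brown allylboration of the aldehyde with (−)-B-allyldiisopinocampheylborane (Et2O, −78 °C; NaOH/H2O2) should give homoallylic alcohol F1 by Si-face attack. Silylation (TBSOTf, 2,6-lutidine) gives silyl ether F2. Oxidative cleavage of the terminal alkene (OsO4 cat., NaIO4, 2,6-lutidine, dioxane/H2O) gives 6, now isolated and purified. Pure 6 is then closed at high dilution in a separate carbene-catalysed benzoin step, where both catalyst antipodes can be tested, and the route is rejoined at 7.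

2. Step 12. Elimination may compete with substitution, both at the iodination (E2 of the activated alcohol) and at the ring closure (E2 of the iodide by the hindered alkoxide), and the iodophosphonium reagent may ionise the tertiary allylic alcohol. Fallback, from 17: Mitsunobu inversion of the secondary hydroxyl (4-nitrobenzoic acid, PPh3, DIAD, THF) gives 4-nitrobenzoate F3. Methanolysis (K2CO3, MeOH) gives trans-diol F4. Selective mesylation of the secondary hydroxyl (MsCl, Et3N, CH2Cl2, −20 °C) gives mesylate F5, and KOt-Bu in THF closes the bridge by sulfonate displacement, rejoining the route at 19.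

3. Step 13. The tertiary radical may capture oxygen on the endo face, or be reduced to the alkane before oxygen capture. Fallback, from 19: polar epoxidation on the exo face (dimethyldioxirane, acetone, 0 °C) gives spiro-epoxide F6. LiAlH4 (THF, 0 °C) opens it at the CH2 carbon, which leaves the exo tertiary alcohol and rejoins the route at 20.

**Further compounds**
F1 | step 3 | (5S)-1-(benzyloxy)-5-hydroxy-3,3-dimethyloct-7-en-2-one | C=CC[C@H](O)CC(C)(C)C(=O)COCc1ccccc1
F2 | step 3 | (5S)-1-(benzyloxy)-5-[(tert-butyldimethylsilyl)oxy]-3,3-dimethyloct-7-en-2-one | C=CC[C@H](O[Si](C)(C)C(C)(C)C)CC(C)(C)C(=O)COCc1ccccc1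
F3 | step 12 | (1S,4S)-4-[(benzyloxy)methyl]-4-hydroxy-3,3-dimethyl-5-methylidenecyclohexyl 4-nitrobenzoate | C=C1C[C@@H](OC(=O)c2ccc(cc2)[N+](=O)[O-])CC(C)(C)[C@@]1(O)COCc3ccccc3
F4 | step 12 | (1S,4S)-1-[(benzyloxy)methyl]-2,2-dimethyl-6-methylidenecyclohexane-1,4-diol | C=C1C[C@@H](O)CC(C)(C)[C@@]1(O)COCc2ccccc2
F5 | step 12 | (1S,4S)-4-[(benzyloxy)methyl]-4-hydroxy-3,3-dimethyl-5-methylidenecyclohexyl methanesulfonate | C=C1C[C@@H](OS(C)(=O)=O)CC(C)(C)[C@@]1(O)COCc2ccccc2
F6 | step 13 | (1R,2S,4R)-1-[(benzyloxy)methyl]-6,6-dimethylspiro[7-oxabicyclo[2.2.1]heptane-2,2'-oxirane] (oxirane oxygen exo) | C1O[C@@]12C[C@H]3CC(C)(C)[C@]2(COCc4ccccc4)O3
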